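All runs come from a simulation for substances that don't exist; scatter was added.

The ratio of target to starting material is the number to follow in this flask, where starting material and coupling partner join reversibly to target; the maple run is the flask itself, followed so far.

- maple: starting material 0.43 M; coupling partner 2.15 M; the very flask that is asked about, followed so far
- flask: starting material 0.43 M; coupling partner 2.15 M; time 15 d

maple run (percent of the starting material charged)

| time / d | target / % | starting material / % |
|---|---|---|
| 0.104 | 44.1 | 56.2 |
| 0.333 | 60.9 | 38.0 |
| 1.04 | 55.0 | 37.4 |
| 3.00 | 38.4 | 40.2 |

(scatter of a reading: 1 percentage point)

1. time, not beyond 15 d, at which the flask holds most target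
2. the amount of target, in percent of the starting material charged, at that time
3. the first time at which target reaches 31%, in the same percent, in d



At the second reading the ratio stands at 1.60. Starting material reads nearly the same at the second and third readings, so forward and back rates are taken to nearly cancel there, and time drops out of the ratio. Dividing that ratio by the coupling partner left, counted as spent into target and nowhere else, gives the balance quotient, 0.849 M⁻¹, an apparent equilibrium constant. Taken as a ceiling, with target and starting material summing to the charge, the ratio gives target 61.6%, and the first reading, read as an exponential approach to that ceiling, gives a relaxation rate of 12.1 d⁻¹. My own reckoning therefore puts 31% of target at 0.0578 d.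

The weak link is a ceiling held still, since target, as a fraction of the charge, sags at 0.0835 d⁻¹ between the second and third readings. Setting the remaining approach slope equal to that sag places the peak at 0.371 d, with target at 60.9%.

The forecast, which says “The target rises fast, peaks, then declines”, gives 60.8% at 0.37 d and reaches the level at 0.056 d, slightly earlier than my reckoning.

The flask gives 61.2% at 0.425 d and reaches the level at 0.0612 d, so the forecast stands. Target in the flask then falls to 50.2% at 1.70 d and 0.768% at 15.0 d, so this flask is to be stopped near its best time.

    starting material + coupling partner ⇌ target (K = 1.05 M⁻¹, k = 0.00230 M⁻¹ min⁻¹)
    starting material → side product (k = 1.22 × 10⁻⁴ min⁻¹)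
    coupling partner → decomposed reagent (k = 2.04 × 10⁻⁴ min⁻¹)

The back reaction holds the flask's peak down: the same run without it reaches 97.2% against 61.2%. Solved for the share of target, with the partner counted as before, the quotient 0.849 M⁻¹ returns 61.5% for this flask. In the neighbour flask charged with 1.1 M of starting material, coupling partner is charged at 1.95 equiv; the same balance gives 56.5%, and the neighbour flask's simulated peak is 56.2%.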